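**Plan**
- Retrosynthetic cuts, in order: the C7'–H bond (back to a C7'–OH, which uncovers a C2-symmetric diol); both C7–aryl and C7'–aryl bonds (to trans-tetrahydrofuran-3,4-dicarbaldehyde and two equivalents of an aryl Grignard reagent); the C8–C8' ring bond (to an acyclic bis-imide of 3,3'-oxydipropionic acid).
- Forward order: the tetrahydrofuran ring (O, C9, C8, C8', C9'), the only ring made, closes first by oxidative dienolate coupling; both aryl groups are joined in one two-directional step; one of the two equivalent benzylic hydroxyls is then removed and the phenols are freed.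
- Enabling feature: C7 and C7' carry the same 4-hydroxy-3-methoxyphenyl ring on a trans-3,4-disubstituted tetrahydrofuran and differ only in the C7 hydroxyl. The target is thus the mono-deoxy form of a diol whose C2 axis runs through the ring oxygen and the midpoint of C8–C8', with homotopic carbinols.
- Stereochemistry: C8 and C8' come from the (R)-4-isopropyloxazolidin-2-one auxiliary in the ring closure; C7 (together with C7') comes from Felkin–Anh addition directed by the neighbouring ring centre.

Key step: step 7

Assumption: the oxidative coupling follows the usual chelated Z-enolate model of N-acyl oxazolidinones (bond formation anti to the isopropyl group). Because the ring oxygen raises the CIP rank of C9 above C8', it is the (R)-auxiliary that gives the (3R,4R) ring on this model.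

**Route**

Step 1
Reactants: 1 3,3'-oxydipropionic acid; 2 (R)-4-isopropyloxazolidin-2-one
Product: 4 acyclic bis-imide 3,3'-oxybis{1-[(R)-4-isopropyl-2-oxooxazolidin-3-yl]propan-1-one}, via bis(pivalic) mixed anhydride 3 (not isolated)
Conditions: PivCl (2.2 equiv), Et3N, THF, −20 °C; then LiCl, 2 (2.1 equiv), −20 °C to rt
Reagents that add atoms: second equivalent of auxiliary 2, (R)-4-isopropyloxazolidin-2-one, CC(C)[C@@H]1COC(=O)N1
Why: N-acylation of an oxazolidinone through a mixed pivalic anhydride with LiCl activation is a standard mild imide synthesis; both carboxyl groups of 1 are acylated, so two molecules of 2 are consumed, and since no strong base is used the 3-alkoxypropanoyl units are not exposed to β-elimination; no stereocentre is formed.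

Step 2
Reactants: 4 acyclic bis-imide
Product: 6 [(3R,4R)-tetrahydrofuran-3,4-diyl]bis{[(R)-4-isopropyl-2-oxooxazolidin-3-yl]methanone}, via dilithium Z,Z-dienolate 5 (not isolated)
Conditions: LiN(iPr)2 (LDA, 2.2 equiv), THF, −78 °C; then anhydrous CuCl2 (2.3 equiv), −78 °C to rt, high dilution
Reagents that add atoms: none
Why: Intramolecular oxidative enolate coupling of an α,ω-dioic bis-imide: CuCl2 oxidises the dienolate and the C8–C8' bond closes the five-membered ring; each chelated Z-enolate bonds on the face anti to its isopropyl group and the two (R)-auxiliaries act in the matched sense, which should give the trans (3R,4R) ring.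

Step 3
Reactants: 6 cyclic bis-imide
Product: 7 [(3S,4S)-tetrahydrofuran-3,4-diyl]dimethanol
Conditions: LiBH4, H2O (2 equiv), THF, 0 °C to rt; minimal aqueous quench, evaporation, extraction of the residue with EtOAc/MeOH
Reagents that add atoms: none
Why: Reductive cleavage of N-acyl oxazolidinones by LiBH4 (hydride attack at the exocyclic carbonyl) gives the primary alcohols and returns auxiliary 2 without touching the ring centres, whose descriptor changes to S only through CIP ranking.

Step 4
Reactants: 7 [(3S,4S)-tetrahydrofuran-3,4-diyl]dimethanol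
Product: 9 (3R,4R)-tetrahydrofuran-3,4-dicarbaldehyde, via bis(alkoxydimethylsulfonium) dichloride 8 (not isolated)
Conditions: (COCl)2, DMSO, CH2Cl2, −78 °C; then Et3N, −78 to 0 °C; rapid cold work-up, crude used at once
Reagents that add atoms: none
Why: Swern oxidation activates both hydroxyls as alkoxysulfonium ions before base is added, so both are oxidised together without a hydroxy-aldehyde stage that could lactolise, and the cold elimination with immediate use limits epimerisation α to the formyl groups.

Step 5
Reactants: 10 4-bromo-2-methoxyphenol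
Product: 11 1-(benzyloxy)-4-bromo-2-methoxybenzene
Conditions: BnBr, K2CO3, DMF, rt
Reagents that add atoms: benzyl bromide, BrCc1ccccc1
Why: Williamson ether synthesis on the phenoxide gives a benzyl ether that tolerates organomagnesium, tin-hydride radical and basic conditions and is removed at the end by hydrogenolysis.

Step 6
Reactants: 11 1-(benzyloxy)-4-bromo-2-methoxybenzene
Product: 12 [4-(benzyloxy)-3-methoxyphenyl]magnesium bromide (titrated THF solution)
Conditions: Mg turnings, cat. I2, THF, reflux
Reagents that add atoms: magnesium, [Mg]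
Why: Grignard reagent formation by insertion of magnesium into the aryl C–Br bond is routine for alkoxy-substituted aryl bromides, and the ether groups are inert.

Step 7
Reactants: 9 (3R,4R)-tetrahydrofuran-3,4-dicarbaldehyde; 12 [4-(benzyloxy)-3-methoxyphenyl]magnesium bromide
Product: 14 (R,R)-[(3R,4R)-tetrahydrofuran-3,4-diyl]bis{[4-(benzyloxy)-3-methoxyphenyl]methanol}, via bis(bromomagnesium) dialkoxide 13 (not isolated)
Conditions: 9 in THF added to 12 (3 equiv), THF, −78 to −20 °C; then sat. aq. NH4Cl
Reagents that add atoms: second equivalent of Grignard reagent 12, [4-(benzyloxy)-3-methoxyphenyl]magnesium bromide, COc1cc([Mg]Br)ccc1OCc1ccccc1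
Why: Each of the two formyl groups of 9 undergoes polar 1,2-addition of one aryl–magnesium bond, so two molecules of 12 are consumed and the C7–aryl and C7'–aryl bonds form without closing any ring; the closest known reaction type is Felkin–Anh-controlled Grignard addition to an α-branched aldehyde, here run in two directions on one C2-symmetric substrate. In the reactive conformer the branched ring carbon (C8' seen from C7, C8 seen from C7') stands perpendicular to the carbonyl as the large group, the ring methylene lies next to the carbonyl oxygen, and the aryl group enters anti to the large group past the small ring hydrogen, which for an (8R) centre gives the (7R) carbinol; a magnesium chelate between the carbonyl oxygen and the ring oxygen would expose the same face. Both new stereocentres, C7 and C7', are therefore set by the adjacent ring centres C8 and C8', and the C2 axis makes the two additions identical, so the (7R,7'R,8R,8'R) diol is expected as the major isomer. The step needs diastereofacial selectivity at both aldehydes and addition in preference to enolisation; the trans ring substituents, the weak basicity of the aryl Grignard reagent at −78 °C and inverse addition into excess reagent should secure these. The trans arrangement also disfavours capture of the second aldehyde by the first alkoxide, because the resulting lactol would be a strained trans-fused bicycle.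

Step 8
Reactants: 14 C2-symmetric diol
Product: 16 O-{(R)-[4-(benzyloxy)-3-methoxyphenyl][(3R,4R)-4-{(R)-[4-(benzyloxy)-3-methoxyphenyl](hydroxy)methyl}tetrahydrofuran-3-yl]methyl} S-methyl carbonodithioate, via sodium xanthate salt 15 (not isolated)
Conditions: NaH (0.9 equiv), CS2 (5 equiv), THF, 0 °C; then MeI, 0 °C to rt; Et3N-deactivated silica
Reagents that add atoms: carbon disulfide, S=C=S; iodomethane, CI
Why: Xanthate formation (alkoxide addition to CS2, then S-methylation) needs no selective reagent because the two hydroxyls are homotopic, so reaction at either gives the same mono-xanthate, and a deficit of NaH keeps double derivatisation low while unreacted 14 is recycled.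

Step 9
Reactants: 16 mono-xanthate
Product: 17 (R)-[4-(benzyloxy)-3-methoxyphenyl]{(3R,4R)-4-[4-(benzyloxy)-3-methoxybenzyl]tetrahydrofuran-3-yl}methanol
Conditions: Bu3SnH (1.5 equiv), Et3B, air, toluene, rt
Reagents that add atoms: none
Why: Barton–McCombie deoxygenation: the stannyl radical adds to the thiocarbonyl sulfur, β-scission releases a stabilised benzylic radical at C7' that abstracts hydrogen from Bu3SnH, and initiation at rt avoids thermal elimination of the benzylic xanthate; the new methylene is not stereogenic and the C7 carbinol is untouched.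

Step 10
Reactants: 17 mono-deoxy bis(benzyl ether)
Product: 18 4-{(R)-hydroxy[(3R,4R)-4-(4-hydroxy-3-methoxybenzyl)tetrahydrofuran-3-yl]methyl}-2-methoxyphenol (target)
Conditions: H2 (1 atm), 10% Pd/C, EtOAc, rt, stopped at consumption of 17
Reagents that add atoms: none
Why: Catalytic hydrogenolysis cleaves aryl benzyl ethers much faster than a free secondary benzylic hydroxyl in neutral EtOAc at 1 atm, so both phenols are freed while C7–OH and the three stereocentres are retained.

**Compound list**

1 | 3,3'-oxydipropionic acid | OC(=O)CCOCCC(=O)O | starting material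
2 | (R)-4-isopropyloxazolidin-2-one | CC(C)[C@@H]1COC(=O)N1 | starting material
3 | 3,3'-oxydipropionic bis(pivalic) anhydride | CC(C)(C)C(=O)OC(=O)CCOCCC(=O)OC(=O)C(C)(C)C | intermediate
4 | 3,3'-oxybis{1-[(R)-4-isopropyl-2-oxooxazolidin-3-yl]propan-1-one} | O=C(CCOCCC(=O)N1[C@H](C(C)C)COC1=O)N1[C@H](C(C)C)COC1=O | intermediate
5 | dilithium (1Z,1'Z)-3,3'-oxybis{1-[(R)-4-isopropyl-2-oxooxazolidin-3-yl]prop-1-en-1-olate} | [Li+].[Li+].[O-]/C(=C\COC/C=C(\[O-])N1[C@H](C(C)C)COC1=O)N1[C@H](C(C)C)COC1=O | intermediate
6 | [(3R,4R)-tetrahydrofuran-3,4-diyl]bis{[(R)-4-isopropyl-2-oxooxazolidin-3-yl]methanone} | O=C([C@H]1COC[C@@H]1C(=O)N1[C@H](C(C)C)COC1=O)N1[C@H](C(C)C)COC1=O | intermediate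
7 | [(3S,4S)-tetrahydrofuran-3,4-diyl]dimethanol | OC[C@H]1COC[C@@H]1CO | intermediate
8 | {[(3R,4R)-tetrahydrofuran-3,4-diyl]bis(methyleneoxy)}bis(dimethylsulfonium) dichloride | C[S+](C)OC[C@H]1COC[C@@H]1CO[S+](C)C.[Cl-].[Cl-] | intermediate
9 | (3R,4R)-tetrahydrofuran-3,4-dicarbaldehyde | O=C[C@H]1COC[C@@H]1C=O | intermediate
10 | 4-bromo-2-methoxyphenol | COc1cc(Br)ccc1O | starting material
11 | 1-(benzyloxy)-4-bromo-2-methoxybenzene | COc1cc(Br)ccc1OCc1ccccc1 | intermediate
12 | [4-(benzyloxy)-3-methoxyphenyl]magnesium bromide | COc1cc([Mg]Br)ccc1OCc1ccccc1 | intermediate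
13 | bis(bromomagnesium) (R,R)-[(3R,4R)-tetrahydrofuran-3,4-diyl]bis{[4-(benzyloxy)-3-methoxyphenyl]methanolate} | COc1cc([C@H](O[Mg]Br)[C@H]2COC[C@@H]2[C@@H](O[Mg]Br)c2ccc(OCc3ccccc3)c(OC)c2)ccc1OCc1ccccc1 | intermediate
14 | (R,R)-[(3R,4R)-tetrahydrofuran-3,4-diyl]bis{[4-(benzyloxy)-3-methoxyphenyl]methanol} | COc1cc([C@H](O)[C@H]2COC[C@@H]2[C@@H](O)c2ccc(OCc3ccccc3)c(OC)c2)ccc1OCc1ccccc1 | intermediate
15 | sodium O-{(R)-[4-(benzyloxy)-3-methoxyphenyl][(3R,4R)-4-{(R)-[4-(benzyloxy)-3-methoxyphenyl](hydroxy)methyl}tetrahydrofuran-3-yl]methyl} carbonodithioate | COc1cc([C@H](OC(=S)[S-])[C@H]2COC[C@@H]2[C@@H](O)c2ccc(OCc3ccccc3)c(OC)c2)ccc1OCc1ccccc1.[Na+] | intermediate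
16 | O-{(R)-[4-(benzyloxy)-3-methoxyphenyl][(3R,4R)-4-{(R)-[4-(benzyloxy)-3-methoxyphenyl](hydroxy)methyl}tetrahydrofuran-3-yl]methyl} S-methyl carbonodithioate | COc1cc([C@H](OC(=S)SC)[C@H]2COC[C@@H]2[C@@H](O)c2ccc(OCc3ccccc3)c(OC)c2)ccc1OCc1ccccc1 | intermediate
17 | (R)-[4-(benzyloxy)-3-methoxyphenyl]{(3R,4R)-4-[4-(benzyloxy)-3-methoxybenzyl]tetrahydrofuran-3-yl}methanol | COc1cc(C[C@H]2COC[C@@H]2[C@@H](O)c2ccc(OCc3ccccc3)c(OC)c2)ccc1OCc1ccccc1 | intermediate
18 | 4-{(R)-hydroxy[(3R,4R)-4-(4-hydroxy-3-methoxybenzyl)tetrahydrofuran-3-yl]methyl}-2-methoxyphenol | COc1cc(C[C@H]2COC[C@@H]2[C@@H](O)c2ccc(O)c(OC)c2)ccc1O | target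

**Step count and risks**

Total step count: 10. Longest linear sequence: 8 steps (steps 1, 2, 3, 4, 7, 8, 9, 10, from 3,3'-oxydipropionic acid).

Steps most likely to fail:

1. Step 2. The lithium enolate may fragment by β-elimination of the tether oxygen, or intermolecular coupling may outrun ring closure. The fallback sets out from auxiliary 2 and comes back at 6. Compound 2 is N-acylated twice with fumaroyl chloride (n-BuLi, THF, −78 °C) to give (E)-1,4-bis[(R)-4-isopropyl-2-oxooxazolidin-3-yl]but-2-ene-1,4-dione F1. The ring is then built by 1,3-dipolar cycloaddition of the parent carbonyl ylide, generated from chloromethyl (trimethylsilyl)methyl ether and CsF in MeCN, to the electron-poor double bond. The suprafacial cycloaddition keeps the E geometry, so only trans adducts can form. These are diastereomers because of the auxiliaries, and the (3R,4R) isomer 6 would be separated by chromatography or crystallisation. No enolate with a β-oxygen is involved.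

2. Step 7. Facial discrimination at one or both formyl groups may be insufficient, or the basic reagent may enolise and epimerise the dialdehyde. The fallback sets out from 14 obtained as a mixture of carbinol epimers and comes back at 14. The mixture is oxidised with Dess–Martin periodinane (CH2Cl2, NaHCO3) to the single diketone [(3R,4R)-tetrahydrofuran-3,4-diyl]bis{[4-(benzyloxy)-3-methoxyphenyl]methanone} F2. Both aryl ketones are then reduced under reagent control with BH3·SMe2 and (S)-2-methyl-CBS-oxazaborolidine, that is (S)-1-methyl-3,3-diphenyltetrahydro-1H,3H-pyrrolo[1,2-c][1,3,2]oxazaborole (Corey–Bakshi–Shibata reduction, THF, −20 °C). This catalyst delivers hydride to give the (R)-carbinol of aryl alkyl ketones, so the (7R,7'R) diol 14 should result independently of the substrate bias.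

3. Step 9. The electron-rich benzylic xanthate may ionise, rearrange from O to S, or undergo syn-elimination before radical cleavage. The fallback sets out from 14 and comes back at target 18. Statistical mono-acetylation (Ac2O, 0.9 equiv, pyridine, cat. DMAP, CH2Cl2, 0 °C; diol recycled) gives (R)-[4-(benzyloxy)-3-methoxyphenyl]{(3R,4R)-4-[(R)-[4-(benzyloxy)-3-methoxyphenyl](hydroxy)methyl]tetrahydrofuran-3-yl}methyl acetate F3. Hydrogenolysis (H2, 10% Pd/C, EtOAc, rt) then cleaves the benzylic C–OAc bond, which is far more labile than the free benzylic C–OH, together with both benzyl ethers, and gives 18 directly.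

**Further compounds**

F1 | step 2 | (E)-1,4-bis[(R)-4-isopropyl-2-oxooxazolidin-3-yl]but-2-ene-1,4-dione | O=C(/C=C/C(=O)N1[C@H](C(C)C)COC1=O)N1[C@H](C(C)C)COC1=O
F2 | step 7 | [(3R,4R)-tetrahydrofuran-3,4-diyl]bis{[4-(benzyloxy)-3-methoxyphenyl]methanone} | COc1cc(C(=O)[C@H]2COC[C@@H]2C(=O)c2ccc(OCc3ccccc3)c(OC)c2)ccc1OCc1ccccc1
F3 | step 9 | (R)-[4-(benzyloxy)-3-methoxyphenyl]{(3R,4R)-4-[(R)-[4-(benzyloxy)-3-methoxyphenyl](hydroxy)methyl]tetrahydrofuran-3-yl}methyl acetate | COc1cc([C@H](OC(C)=O)[C@H]2COC[C@@H]2[C@@H](O)c2ccc(OCc3ccccc3)c(OC)c2)ccc1OCc1ccccc1
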